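Slowness is what the earlier runs end on, so the end of a flask is reckoned here from rates, given as fractions of the charge per day.

| flask | free monomer | protic impurity | initiator | remark | time |
|---|---|---|---|---|---|
| delta | 0.050 M | 7 mM | 2 mM | run made earlier |  |
| theta | 0.050 M | 14 mM | 2 mM | run made earlier |  |
| dusk | 0.050 M | 5.00 mM | 2.0 mM |  | 6.0 d |
| noon | 0.050 M | 10.0 mM | 2.0 mM |  | 6.0 d |

| run | time / d | monomer in chains / % | free monomer / % |
|---|---|---|---|
| delta | 0.625 | 0.6 | 61.6 |
| delta | 1.25 | 2.3 | 48.5 |
| delta | 2.00 | 3.6 | 41.4 |
| delta | 3.00 | 6.3 | 35.8 |
| delta | 4.00 | 9.8 | 33.7 |
| theta | 0.250 | 0 | 61.8 |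
| theta | 0.833 | 1.0 | 46.3 |
| theta | 1.67 | 3.2 | 37.6 |
| theta | 2.50 | 4.3 | 32.8 |
| theta | 3.00 | 5.4 | 30.9 |
| theta | 4.00 | 7.5 | 29.2 |

(scatter of a reading: 0.5 percentage points)

- which of these there is most of at the end, counted by the free monomer in it, dusk (monomer in chains / free monomer)
- which of these there is most of at the end, counted by the free monomer in it, noon (monomer in chains / free monomer)
- final amount of the leader among these, as a percentage of the free monomer charged, in dusk
- final amount of the leader among these, as a percentage of the free monomer charged, in noon



1. How fast at the start: over the first interval of the delta run, free monomer falls at 0.614 /d, while monomer in chains rises at 0.00960 /d. The first rate is therefore far larger than the second.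

2. What slows it: between 3.00 d and 4.00 d, the delta fall is down to 0.0210 /d, slower by a factor of 29.2. Chains now rise at 0.0350 /d. The exchange rate, meaning the free monomer lost per unit of charge gained by chains late in a run, is therefore 0.600. With a scatter of 0.5 percentage points on each reading, this is a rough reading.

3. What the slowing means: 2.00 d remain. Holding both delta rates, chains are reckoned to reach 16.8% and free monomer 29.5%. Going round once more, with the fall taken as pseudo-first-order in free monomer and scaled to the new mean, gives 29.9%.

4. Impurity: at 4.00 d, the theta run lies 4.5 points below delta for 7.00 mM more protic impurity. Shifting pro rata gives free monomer of 31.2% in dusk and 28.0% in noon. Both stand above the chains reckoned from the delta rates.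

The forecast names free monomer for dusk at 33.5% and free monomer for noon at 29.7%, holding that “free monomer relaxes reversibly into a hidden reservoir”. The reckoning above agrees on the leader but lies lower in dusk and in noon.

The simulation gives free monomer leading in dusk at 31.2% and free monomer leading in noon at 28.4%, with chains at 17.6% and 14.5%.

    initiator → spent initiator (k = 1.30 × 10⁻⁷ /min)
    protic impurity + free monomer → quenched substrate (k = 0.360 /M/min)
    free monomer + living end → monomer in chains + living end, rate k3*[living end]*[free monomer] (k = 0.130 /M/min)
    free monomer ⇌ dormant form (K = 1.20, k = 4.20 × 10⁻⁴ /min)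
    free monomer + initiator → living end + monomer in chains (k = 0.00200 /M/min)

In dusk, from 3.00 d to 6.00 d, free monomer goes from 38.1% to 31.2% while chains go from 7.15% to 17.6%. That is an exchange rate of 0.660, against the 0.600 read in delta. A neighbour flask is dusk with initiator raised to 0.0034 M, and it ends with 26.8% in chains, 9.2 points above dusk. The exchange rate then puts its free monomer at 25.7%, and that neighbour flask holds 26.3%.

All runs stem from a simulated flask from invented constants, noise included.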